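**Retrosynthetic overview**
1. Target 8 ⇐ 5, (13S)-labd-8(17)-en-15-yl acetate: the C18 carboxyl C–O bonds, and with them the C4 stereocentre, are made last by site-selective oxidation of the equatorial 4α-methyl group.
2. 5 ⇐ 4: the exocyclic 8(17)-alkene comes from syn-elimination of the tertiary 8α-acetate.
3. 4 ⇐ 3: the C13 stereocentre comes from asymmetric hydrogenation of the (13E)-allylic acetate.
4. 3 ⇐ 2 ⇐ 1: the C15–O bond comes from 1,3-transposition of the tertiary allylic acetate of sclareol diacetate.
5. Rings: ring A and ring B, with C5, C9 and C10, are taken intact from (−)-sclareol; no ring is formed in the route.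

Assumption: the SMILES is read as (13S)-15-acetoxylabd-8(17)-en-18-oic acid (4R,5R,9S,10R,13S; carboxyl on the equatorial 4α position as in abietic acid, i.e. the C4 epimer of imbricatolic acid acetate); the recombinant P450 of step 5 is a catalyst made by heterologous expression, not a starting material.

**Route**

Step 1
Reactants: 1 (−)-sclareol
Product: 2 sclareol diacetate
Conditions: AcCl (6 equiv), PhNMe2 (8 equiv), CH2Cl2, 0 to 23 °C
Reagents that add atoms: acetyl chloride, CC(=O)Cl
Why: Base-buffered O-acylation of both tertiary alcohols (no free acid, so the allylic tertiary centre does not ionise); no stereocentre is touched.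

Step 2
Reactants: 2 sclareol diacetate
Product: 3 (13E)-labd-13-ene-8α,15-diyl diacetate
Conditions: PdCl2(MeCN)2 (5 mol%), THF, 23 °C
Reagents that add atoms: none
Why: Overman-type palladium dichloride-catalysed [3,3]-sigmatropic (cyclisation-induced) transposition of the tertiary allylic acetate forms the C15–O bond as the C13–O bond breaks and is driven to the trisubstituted alkene; the 13E isomer predominates, and the minor 13Z isomer is removed on AgNO3–silica and re-equilibrated with the same catalyst.

Step 3
Reactants: 3 (13E)-labd-13-ene-8α,15-diyl diacetate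
Product: 4 (13S)-labdane-8α,15-diyl diacetate
Conditions: H2 (50 bar), [Ir(cod)(L)]BArF (1 mol%), CH2Cl2, 23 °C
Reagents that add atoms: none
Why: Pfaltz-type iridium asymmetric hydrogenation with a chiral pyridine–phosphinite N,P ligand (L = (R)-8-(di-tert-butylphosphinooxy)-2-phenyl-5,6,7,8-tetrahydroquinoline, BArF = B[3,5-(CF3)2C6H3]4), a catalyst class that reduces farnesol and tocotrienyl acetate with high selectivity, adds H2 to one face of the only alkene and sets C13 as S; the ligand antipode is fixed beforehand as the one that turns (E)-geranyl acetate into (S)-citronellyl acetate, the exact topological model of C13.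

Step 4
Reactants: 4 (13S)-labdane-8α,15-diyl diacetate
Product: 5 (13S)-labd-8(17)-en-15-yl acetate
Conditions: 2,4,6-collidine, reflux (171 °C)
Reagents that add atoms: none
Why: Ester pyrolysis (thermal syn-elimination) removes only the tertiary 8α-acetate, the primary acetate being inert at this temperature; the freely rotating C17 methyl offers three hydrogens in a strain-free syn-periplanar geometry whereas the ring hydrogens at C7 and C9 are held gauche in the rigid trans-decalin, so the exocyclic 8(17)-alkene should be the main product (minor 7-ene and 8-ene isomers are removed on AgNO3–silica), and no stereocentre is touched.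

Step 5
Reactants: 5 (13S)-labd-8(17)-en-15-yl acetate
Product: 8 (13S)-15-acetoxylabd-8(17)-en-18-oic acid, via 18-alcohol 6 (not isolated), via 18-aldehyde 7 (not isolated)
Conditions: CYP720B4 + NADPH-cytochrome P450 reductase (S. cerevisiae microsomes), NADP+ (cat.), D-glucose, glucose dehydrogenase, air, KH2PO4/K2HPO4 buffer pH 7.5, 2% DMSO, 30 °C
Reagents that add atoms: dioxygen, O=O
Why: Proposed new method: the conifer resin-acid P450 CYP720B4 is known to oxidise the equatorial 4α-methyl (C18) of tricyclic abietane and pimarane olefins, alcohols and aldehydes three times in succession to the acid (hydrogen abstraction by the haem iron-oxo species and oxygen rebound, repeated on the alcohol via the gem-diol and on the aldehyde), and the bicyclic labdane 5, a substrate type on which this has not been shown, presents the identical ring A/ring B trans-decalin and 4α-methyl to the haem while its flexible acetoxyalkyl chain fills the pocket of the missing ring, so the same site selectivity should form the C18–O bonds and, by choosing the 4α over the 4β methyl, set C4 as R; the closest known reaction is the CYP720B4 oxidation of abietadiene and isopimaradiene to abietic and isopimaric acid.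

**Compound list**
1 | (−)-sclareol, (13R)-labd-14-ene-8α,13-diol | C[C@@]1(O)CC[C@@H]2[C@](C)(CCCC2(C)C)[C@H]1CC[C@@](C)(O)C=C | starting material
2 | sclareol diacetate, (13R)-labd-14-ene-8α,13-diyl diacetate | C[C@@]1(OC(C)=O)CC[C@@H]2[C@](C)(CCCC2(C)C)[C@H]1CC[C@@](C)(OC(C)=O)C=C | intermediate
3 | (13E)-labd-13-ene-8α,15-diyl diacetate | C[C@@]1(OC(C)=O)CC[C@@H]2[C@](C)(CCCC2(C)C)[C@H]1CC/C(C)=C/COC(C)=O | intermediate
4 | (13S)-labdane-8α,15-diyl diacetate | C[C@@]1(OC(C)=O)CC[C@@H]2[C@](C)(CCCC2(C)C)[C@H]1CC[C@H](C)CCOC(C)=O | intermediate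
5 | (13S)-labd-8(17)-en-15-yl acetate | C=C1CC[C@@H]2[C@](C)(CCCC2(C)C)[C@H]1CC[C@H](C)CCOC(C)=O | intermediate
6 | (13S)-18-hydroxylabd-8(17)-en-15-yl acetate (18-alcohol, not isolated) | C=C1CC[C@@H]2[C@](C)(CCC[C@@]2(C)CO)[C@H]1CC[C@H](C)CCOC(C)=O | intermediate
7 | (13S)-18-oxolabd-8(17)-en-15-yl acetate (18-aldehyde, not isolated) | C=C1CC[C@@H]2[C@](C)(CCC[C@@]2(C)C=O)[C@H]1CC[C@H](C)CCOC(C)=O | intermediate
8 | (13S)-15-acetoxylabd-8(17)-en-18-oic acid | C=C1CC[C@@H]2[C@](C)(CCC[C@@]2(C)C(=O)O)[C@H]1CC[C@H](C)CCOC(C)=O | target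

**Step count**
Total steps: 5. Longest linear sequence: 5 steps (1 → 2 → 3 → 4 → 5 → 8).

**Steps most likely to fail**

Step 5 (the proposed new step). The enzyme may not turn over a bicyclic substrate, may stall at 6 or 7, or the microsomal preparation may hydrolyse the acetate; partial oxidation to 6 or 7 can be finished chemically with TEMPO/PhI(OAc)2 and NaClO2. The fallback uses known chemistry only, sets out from 1 and comes back at 8, and installs the C18 oxygen first instead of last. Incubation of 1 with growing cultures of Mucor plumbeus, a documented biotransformation of sclareol, gives beside the 3β-hydroxy isomer 18-hydroxysclareol F1, which is separated on silica. TEMPO (cat.)/PhI(OAc)2 in MeCN–H2O oxidises its only primary alcohol to (13R)-8α,13-dihydroxylabd-14-en-18-oic acid F2. AcCl/PhNMe2, then aqueous NaHCO3 to hydrolyse the mixed anhydride, gives (13R)-8α,13-diacetoxylabd-14-en-18-oic acid F3. PdCl2(MeCN)2 in THF gives (13E)-8α,15-diacetoxylabd-13-en-18-oic acid F4. Hydrogenation as in step 3 gives (13S)-8α,15-diacetoxylabdan-18-oic acid F5, and thermolysis in collidine as in step 4 gives 8.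

Step 4. The thermal syn-elimination may give too much of the endocyclic 7-ene and 8-ene isomers. The fallback sets out from 4 and comes back at 5, and replaces it by a low-temperature anti-elimination of the free tertiary alcohol. LiAlH4 in THF removes both acetates to give (13S)-labdane-8α,15-diol F6. Ac2O/pyridine at 0 °C acetylates only the primary hydroxyl to give (13S)-8α-hydroxylabdan-15-yl acetate F7. SOCl2/pyridine in CH2Cl2 at −78 °C converts the equatorial 8α-hydroxyl into a chlorosulfite whose only anti-periplanar β-hydrogens are those of the C17 methyl, so E2 elimination gives 5.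

Step 3. The iridium hydrogenation may give insufficient selectivity at C13 (also through residual 13Z isomer) or its acidic hydride may ionise or hydrogenolyse an acetate. The fallback sets out from 3 and comes back at 4, and switches to hydroxyl-directed hydrogenation. K2CO3 in MeOH cleaves only the primary allylic acetate to give (13E)-8α-acetoxylabd-13-en-15-ol F8, whose E and Z forms are also easier to separate than the acetates. Noyori hydrogenation with Ru(OAc)2[(R)-BINAP], H2 (30 bar), MeOH, 23 °C, the antipode that turns geraniol into (S)-citronellol, gives (13S)-8α-acetoxylabdan-15-ol F9. Ac2O/pyridine returns 4.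

**Further compounds**
F1 | step 5 | 18-hydroxysclareol, (13R)-labd-14-ene-8α,13,18-triol | C[C@@]1(O)CC[C@@H]2[C@](C)(CCC[C@@]2(C)CO)[C@H]1CC[C@@](C)(O)C=C
F2 | step 5 | (13R)-8α,13-dihydroxylabd-14-en-18-oic acid | C[C@@]1(O)CC[C@@H]2[C@](C)(CCC[C@@]2(C)C(=O)O)[C@H]1CC[C@@](C)(O)C=C
F3 | step 5 | (13R)-8α,13-diacetoxylabd-14-en-18-oic acid | C[C@@]1(OC(C)=O)CC[C@@H]2[C@](C)(CCC[C@@]2(C)C(=O)O)[C@H]1CC[C@@](C)(OC(C)=O)C=C
F4 | step 5 | (13E)-8α,15-diacetoxylabd-13-en-18-oic acid | C[C@@]1(OC(C)=O)CC[C@@H]2[C@](C)(CCC[C@@]2(C)C(=O)O)[C@H]1CC/C(C)=C/COC(C)=O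
F5 | step 5 | (13S)-8α,15-diacetoxylabdan-18-oic acid | C[C@@]1(OC(C)=O)CC[C@@H]2[C@](C)(CCC[C@@]2(C)C(=O)O)[C@H]1CC[C@H](C)CCOC(C)=O
F6 | step 4 | (13S)-labdane-8α,15-diol | C[C@@]1(O)CC[C@@H]2[C@](C)(CCCC2(C)C)[C@H]1CC[C@H](C)CCO
F7 | step 4 | (13S)-8α-hydroxylabdan-15-yl acetate | C[C@@]1(O)CC[C@@H]2[C@](C)(CCCC2(C)C)[C@H]1CC[C@H](C)CCOC(C)=O
F8 | step 3 | (13E)-8α-acetoxylabd-13-en-15-ol | C[C@@]1(OC(C)=O)CC[C@@H]2[C@](C)(CCCC2(C)C)[C@H]1CC/C(C)=C/CO
F9 | step 3 | (13S)-8α-acetoxylabdan-15-ol | C[C@@]1(OC(C)=O)CC[C@@H]2[C@](C)(CCCC2(C)C)[C@H]1CC[C@H](C)CCO
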